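**Numbering used throughout:** 1 2,3,4-trihydroxybenzaldehyde; 2 its 3,4-dibenzyl ether; 3 4-(benzyloxy)benzaldehyde; 4 aryl alkyne; 5 catechol alkenylboronate (not isolated); 6 (E)-alkenylboronic acid; 7 racemic 2H-chromene; 8 racemic cis-diol; 9 unit B alcohol (3-O-camphanate); 10 dimethyl acetal of 2; 11 mixed acetal; 12 pinacolborane; 13 (Z)-alkenylboronate; 14 alkoxy ortho-quinone methide (not isolated); 15 C3-borylated dimer; 16 its C3 alcohol; 17 hexa-O-benzyl ether of the target; 18 target.

## Analysis of the target

Compound 18 is an ether-linked dimer of two 2-arylchromans (flavans). Each half is a 7,8,4'-trihydroxyflavan-3,4-diol, and the two C4 carbons share one oxygen, so the link is a dibenzylic ether between two secondary carbons. Unit A (the half written first in the SMILES; ring C = O1, C2, C3, C4, C4a, C8a) is 2R,3R,4R, with the C2 aryl group, the C3 hydroxyl and the C4 ether oxygen all on one face. Unit B is 2S,3R,4R, the C2 epimer: its aryl group is trans to the C3 hydroxyl, while the C3 and C4 oxygens are again cis. The six stereocentres thus form two contiguous triads that differ only at C2. The sensitive groups are the two catechols and two phenols (oxidation), the two C4–O bonds (each ionises to a cation stabilised by O1 and the C7 oxygen, and each is open to hydrogenolysis), and the C2–O1 bonds next to para-oxygenated aryl rings (epimerisation through quinone methides). The hard part is the ether: it joins two hindered benzylic carbons, and in unit A it must stand cis to the C3 oxygen, whereas a nucleophile adding to a C4 cation arrives trans to it. The strategy rests on ring C of unit A: its cis C2-aryl/C3–O/C4–O pattern is what endo [4+2] addition of a cis-alkene across the oxa-diene C4=C4a–C8a=O1 leaves behind, the diene being an ortho-quinone methide of ring A that already carries the unit B oxygen on C4.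

## Retrosynthetic reasoning

**18 back to 17 and 16.** The six phenolic O–benzyl bonds and the C3 ester of unit B are cut last. Benzyl on every phenol allows one neutral hydrogenolysis, and aryl benzyl ethers should cleave faster than the crowded C4–O–C4 ether. The ester is removed one step earlier, while nothing in the molecule is air-sensitive.

**16 back to 15.** The C3–O bond of unit A is traced to a C3–B bond. An oxygen cannot sit on the alkene carbon that becomes C3, because an enol ether would add the other way round and place its oxygen at C2. Boron does not reverse the polarity of the alkene and is exchanged for hydroxyl with retention.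

**15 back to 11 and 13 through 14 (key disconnection).** The bonds O1–C2 and C3–C4 of unit A are cut together. This removes ring C of unit A and its three stereocentres in one operation and leaves the C4–O–C4 oxygen as the alkoxy substituent of quinone methide 14, so the ether is never made by substitution at C4 of unit A. The forward reaction has to add the (Z)-alkene of 13 with boron at C3, endo, and on one face of 14.

**11 back to 9 and 10.** The acetal C–O bond to unit B is cut. Acetal exchange attaches the hindered C4 hydroxyl of 9 to a carbon that is not stereochemically relevant (both acetal epimers give 14) and uses the same aldehyde 2 that also supplies ring A of unit B.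

**9 back to 8 and 7.** The C3–O and C4–O bonds of unit B are traced to the C3=C4 alkene of 7. An osmium-mediated cis-dihydroxylation anti to the C2 aryl group gives exactly the 2,3-trans-3,4-cis array. An enantiopure camphanoyl group on O3 resolves the racemate and protects O3 in the same operation, and as an acyloxy group next to C4 it makes that carbon harder to ionise.

**7 back to 2 and 6.** The C3–C4... more precisely the C4–C(alkenyl) and O1–C2 bonds of the chromene are cut (Petasis condensation followed by oxa-6π ring closure). Ring C of unit B then comes from two fragments in one step.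

**6 and 13 back to 4, 3 and 12.** Both alkene geometries come from one alkyne: syn hydroboration gives the (E)-boron compound 6 for unit B, formal trans hydroboration with 12 gives the (Z)-boronate 13 for unit A. Alkyne 4 is one carbon longer than aldehyde 3.

**10 and 2 back to 1.** Acetalisation, and selective benzylation of the two hydroxyls of 1 that are not tied up in the hydrogen bond to the formyl group.

## Alternatives that were turned down

**Alternative 1:** Both O1–C8a bonds are disconnected. In the forward direction a copper-catalysed double intramolecular O-arylation would convert the open-chain dibromo diol A2 into the octa-O-benzyl ether A1. This alternative is stronger on precedent: intramolecular arylation of secondary benzylic alkoxides is an established chroman synthesis, C2 is untouched, no acid is involved, and one hydrogenolysis finishes the synthesis. Against it, the key step makes no stereocentre and no C–C bond. All six stereocentres and the C4–O–C4 ether must already be present in A2, where the ether would have to be formed between two acyclic secondary benzylic carbons with no ring to bias either face. Each aryl bromide is also flanked by a benzyloxy group and a branched benzylic carbon, the worst case for copper insertion, and this is needed twice. In its place the chosen strategy creates the ring, the ether-bearing stereocentre and two more centres in the key step, from fragments two to six steps from commercial materials.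

**Alternative 2:** The configuration at C2 of unit B is disconnected: the O1–C2 bond is broken and re-formed. An amidine base would open ring C of the all-cis unit B of A4 through a para-quinone methide (free 4'-hydroxyl) and the ring A phenoxide would re-add from the other face to give A3. In its favour, both halves could come from one all-cis monomer, and base-induced C2 epimerisation of flavans with a free 4'-hydroxyl is known behaviour. This alternative is stronger on the number of distinct building blocks. Against it, the step is an equilibration, so A3 and A4 would have to be separated. The ring-opened intermediate also carries a ring A phenoxide ortho to C4, which can expel the C4 ether oxygen and cut the dimer. Finally, A4 needs the difficult all-cis triad twice and an unsymmetrical protection pattern anyway. The chosen strategy instead sets the trans/cis array of unit B by a directed dihydroxylation at the monomer stage and needs the all-cis triad only once.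

**Alternative 3:** The bonds C5–C6 and C4a–C8a of ring A of unit B are disconnected. A palladium-catalysed Stille coupling of chlorocyclobutenone A6 with alkenylstannane A7, then electrocyclic opening to a dienylketene, 6π closure and tautomerisation, would give phenol A5; ring C of unit B would then be closed at C2 with inversion. In its favour, the 1,2,3-trioxygenated ring is built with unambiguous regiochemistry, and this alternative is as strong as the chosen one in using neutral conditions for its key step. Against it, it constructs a benzene ring that 1 supplies ready-made and sets no stereocentre. A7 must already contain unit A, the ether and three acyclic stereocentres, so every stereochemical problem lies upstream. The thermal step exposes an ionisable dibenzylic ether to heat, and the later ring closure at a para-alkoxybenzylic carbinol invites loss of configuration. Step economy is much poorer than in the chosen route, which takes both aromatic rings from commercial aldehydes.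

Key step: step 10

**Remarks on the chemistry.**
- Compounds 7 and 8 are racemates; for 8 the SMILES shows the enantiomer that is carried on. The enantiomers are parted in step 6 as diastereomeric camphanates, and the configuration of 9 is assumed to be confirmed by X-ray analysis against the known camphanoyl centres.
- The acetal carbon of 11 is left undefined because both epimers give 14.
- A cyclic carbonate on ring A of unit B was considered as a way to disarm C4 of unit B. It would not survive the amine of step 4 or the peroxoborate of step 11, which would then meet a free catechol. All phenols are therefore benzyl ethers, and the acyloxy group at C3 of unit B takes over the disarming role.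

## Steps

Step 1
Reactants: 1 2,3,4-trihydroxybenzaldehyde
Product: 2 3,4-bis(benzyloxy)-2-hydroxybenzaldehyde
Conditions: BnBr (2.05 equiv), K2CO3 (2.1 equiv), DMF, rt
Reagents that add atoms: benzyl bromide, BrCc1ccccc1
Why: Williamson etherification; the 4- and 3-hydroxyls are alkylated while the 2-hydroxyl stays locked in the hydrogen bond to the formyl oxygen, the chelation-controlled selectivity routinely used with 2,3,4-trihydroxyacetophenone.

Step 2
Reactants: 3 4-(benzyloxy)benzaldehyde
Product: 4 1-(benzyloxy)-4-ethynylbenzene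
Conditions: dimethyl (1-diazo-2-oxopropyl)phosphonate (1.3 equiv), K2CO3 (2 equiv), MeOH, rt
Reagents that add atoms: dimethyl (1-diazo-2-oxopropyl)phosphonate, CC(=O)C(=[N+]=[N-])P(=O)(OC)OC
Why: Seyferth–Gilbert homologation in its Ohira–Bestmann form; methoxide unmasks the diazomethylphosphonate anion, which olefinates the non-enolisable aldehyde and loses nitrogen to a carbene that rearranges to the terminal alkyne.

Step 3
Reactants: 4 1-(benzyloxy)-4-ethynylbenzene
Product: 6 [(E)-2-(4-benzyloxyphenyl)ethenyl]boronic acid, via catechol alkenylboronate 5 (not isolated)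
Conditions: catecholborane (1.1 equiv), THF, 70 °C; then H2O, rt
Reagents that add atoms: catecholborane, B1Oc2ccccc2O1; water, O
Why: Uncatalysed syn hydroboration of a terminal arylalkyne places boron on the terminal carbon and gives the (E)-alkenylboronate, which water hydrolyses to the boronic acid.

Step 4
Reactants: 2 3,4-bis(benzyloxy)-2-hydroxybenzaldehyde; 6 [(E)-2-(4-benzyloxyphenyl)ethenyl]boronic acid
Product: 7 rac-7,8-bis(benzyloxy)-2-[4-(benzyloxy)phenyl]-2H-chromene
Conditions: Bn2NH (0.4 equiv), 1,4-dioxane, 90 °C
Reagents that add atoms: none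
Why: Amine-catalysed Petasis borono-Mannich reaction; the styryl group is delivered from the phenoxide-bound boronate to the iminium carbon, the amine is then expelled to an ortho-quinone methide that closes by oxa-6π electrocyclisation, giving the racemic 2H-chromene.

Step 5
Reactants: 7 rac-7,8-bis(benzyloxy)-2-[4-(benzyloxy)phenyl]-2H-chromene
Product: 8 rac-(2S,3R,4R)-7,8-bis(benzyloxy)-2-[4-(benzyloxy)phenyl]chromane-3,4-diol
Conditions: OsO4 (2 mol%), NMO (1.5 equiv), acetone/H2O 8:1, rt
Reagents that add atoms: osmium tetroxide (catalytic oxygen carrier), O=[Os](=O)(=O)=O; N-methylmorpholine N-oxide, C[N+]1([O-])CCOCC1; water, O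
Why: Catalytic cis-dihydroxylation; OsO4 adds suprafacially to C3=C4 from the face opposite the C2 aryl group, which should give the 2,3-trans-3,4-cis diol, the relative configuration of unit B.

Step 6
Reactants: 8 rac-(2S,3R,4R)-7,8-bis(benzyloxy)-2-[4-(benzyloxy)phenyl]chromane-3,4-diol
Product: 9 (2S,3R,4R)-7,8-bis(benzyloxy)-2-[4-(benzyloxy)phenyl]-4-hydroxychroman-3-yl (1S,4R)-camphanate
Conditions: (1S)-camphanic chloride (1.1 equiv), 2-aminoethyl diphenylborinate (10 mol%), i-Pr2NEt (1.5 equiv), MeCN, 0 °C to rt; separation of the two diastereomeric esters (crystallisation, otherwise chromatography)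
Reagents that add atoms: (1S,4R)-camphanic chloride, ClC(=O)[C@@]12CC[C@@](C)(C(=O)O1)C2(C)C
Why: Borinic acid-catalysed regioselective acylation of a cis-1,2-diol; the borinate complex is acylated at the accessible equatorial O3 and not at the pseudoaxial benzylic O4 next to the peri C5–H, and the enantiopure acyl group turns the two enantiomers into separable diastereomers (classical resolution), so the ester resolves and protects in one operation.

Step 7
Reactants: 2 3,4-bis(benzyloxy)-2-hydroxybenzaldehyde
Product: 10 2,3-bis(benzyloxy)-6-(dimethoxymethyl)phenol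
Conditions: HC(OMe)3 (5 equiv), PPTS (5 mol%), MeOH, rt to 40 °C; Et3N quench, evaporation
Reagents that add atoms: trimethyl orthoformate, COC(OC)OC; methanol, CO
Why: Acid-catalysed acetalisation driven by the orthoformate as water scavenger; basic work-up keeps the ionisable ortho-hydroxybenzyl acetal intact.

Step 8
Reactants: 9 (2S,3R,4R)-7,8-bis(benzyloxy)-2-[4-(benzyloxy)phenyl]-4-hydroxychroman-3-yl (1S,4R)-camphanate; 10 2,3-bis(benzyloxy)-6-(dimethoxymethyl)phenol (1.5 equiv)
Product: 11 (2S,3S,4R)-7,8-bis(benzyloxy)-2-[4-(benzyloxy)phenyl]-4-{[3,4-bis(benzyloxy)-2-hydroxyphenyl](methoxy)methoxy}chroman-3-yl (1S,4R)-camphanate (both epimers at the acetal carbon)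
Conditions: PPTS (5 mol%), 5 Å MS, PhMe, 35 °C, reduced pressure; Et3N; chromatography on Et3N-deactivated silica
Reagents that add atoms: none
Why: Acid-catalysed acetal exchange; 10 ionises to its methoxy oxocarbenium ion, the C4 hydroxyl of 9 adds, and removal of methanol by sieves and reduced pressure pulls the equilibrium to the mixed acetal, whose acetal configuration is immaterial.

Step 9
Reactants: 4 1-(benzyloxy)-4-ethynylbenzene (1.2 equiv); 12 pinacolborane
Product: 13 2-[(Z)-2-(4-benzyloxyphenyl)ethenyl]-4,4,5,5-tetramethyl-1,3,2-dioxaborolane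
Conditions: [Rh(cod)Cl]2 (1.5 mol%), P(i-Pr)3 (6 mol%), Et3N (1 equiv), cyclohexane, rt
Reagents that add atoms: none
Why: Rhodium-catalysed formal trans-hydroboration of a terminal alkyne; rearrangement to a rhodium vinylidene followed by B–H addition places boron cis to the aryl group, and the amine with the bulky phosphine suppresses the ordinary syn pathway.

Step 10
Reactants: 11 mixed methyl acetal of 2 with unit B alcohol 9; 13 (Z)-alkenylboronate (2 equiv)
Product: 15 all-cis C3-borylated dimer (unit A: (2S,3R,4S)-7,8-bis(benzyloxy)-2-(4-benzyloxyphenyl)-3-(4,4,5,5-tetramethyl-1,3,2-dioxaborolan-2-yl)chroman-4-yl; unit B: the camphanate of 9; linked C4–O–C4), via alkoxy ortho-quinone methide 14 (not isolated)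
Conditions: Sc(OTf)3 (10 mol%), 4 Å MS, CH2Cl2, −40 to −10 °C; Et3N quench at −40 °C
Reagents that add atoms: none
Why: Proposed new method: Sc(OTf)3 ionises the methoxy group of 11 (the sieves take up the methanol) and the phenol loses its proton, giving the (E)-configured alkoxy ortho-quinone methide 14, an electron-poor oxa-diene O1=C8a–C4a=C4. The electron-rich alkene of 13 adds with its boron-bearing carbon to C4, because the charge building up on the other carbon is benzylic to the 4-benzyloxyphenyl ring and β to the C–B bond, and the quinone methide oxygen closes onto that carbon in the same concerted but asynchronous inverse-demand hetero-Diels–Alder event (bonds C3–C4 and O1–C2). The closest known reaction type is the Sc(OTf)3-promoted three-component union of a salicylaldehyde, trimethyl orthoformate and a styrene to 2,4-cis-4-methoxy-2-arylchromans; not yet shown are a stereogenic secondary alkoxy group on the quinone methide and a 1,2-disubstituted alkenylboronate as the 2π partner. Ring C of unit A (six-membered) is closed by this [4+2] cycloaddition, at its stepwise limit by capture of the benzylic cation by the ring A phenoxide. At C2 and C3 the cis relationship is carried over suprafacially from the (Z)-alkene, and at C4 the relationship to C2 and C3 follows from endo approach of the aryl- and boron-bearing alkene to the (E)-quinone methide, the orientation that gives 2,4-cis chromans in the known reaction, so aryl, boron and the C4 oxygen end up on one face. The absolute sense is set by the unit B stereocentre on the quinone methide oxygen: with the C4–H of unit B eclipsing the O–C4 bond of the methide, C3 of unit B with its camphanoyloxy group covers the Re face of C4 and the alkene is expected on the Si face, which leads to the configuration of 16 to 18 (written 2S,3R,4S in 15 only because boron ranks below carbon). The step needs regioselectivity (boron at C3), endo and π-facial selectivity, and ionisation of the acetal in preference to the C4–O bond of unit B; the first comes from benzylic charge stabilisation, the last from the acyloxy group next to C4 of unit B, which disarms that carbon, and from low temperature with catalytic acid, which should also keep 15 from re-ionising at C4. If substrate control of the face proves weak, the matched enantiomer of a pybox ligand on Sc(OTf)3 is the first adjustment.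

Step 11
Reactants: 15 all-cis C3-borylated dimer
Product: 16 (2S,3R,4R)-7,8-bis(benzyloxy)-2-[4-(benzyloxy)phenyl]-4-{[(2R,3R,4R)-7,8-bis(benzyloxy)-2-[4-(benzyloxy)phenyl]-3-hydroxychroman-4-yl]oxy}chroman-3-yl (1S,4R)-camphanate
Conditions: NaBO3·4H2O (5 equiv), THF/H2O 1:1, rt
Reagents that add atoms: sodium perborate tetrahydrate (dimeric peroxoborate), [Na+].[Na+].O[B-]1(O)OO[B-](O)(O)OO1
Why: Oxidation of a secondary alkyl pinacol boronate; C3 migrates from boron to the peroxide oxygen with retention, so the new hydroxyl stays cis to the C2 aryl group and the C4 oxygen, and the mild base should spare the ester, the benzyl ethers and the gauche β-oxygens.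

Step 12
Reactants: 16 C3 alcohol with camphanate on unit B
Product: 17 (2R,3R,4R)-7,8-bis(benzyloxy)-2-[4-(benzyloxy)phenyl]-4-{[(2S,3R,4R)-7,8-bis(benzyloxy)-2-[4-(benzyloxy)phenyl]-3-hydroxychroman-4-yl]oxy}chroman-3-ol
Conditions: NaOMe (0.2 equiv), MeOH/THF 2:1, rt to 40 °C
Reagents that add atoms: none
Why: Base-catalysed transesterification (Zemplén-type methanolysis) removes the camphanoyl group; no stereocentre is touched, and with all phenols still benzylated nothing is air-sensitive.

Step 13
Reactants: 17 hexa-O-benzyl ether of the target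
Product: 18 (2R,3R,4R)-2-(4-hydroxyphenyl)-4-{[(2S,3R,4R)-3,7,8-trihydroxy-2-(4-hydroxyphenyl)chroman-4-yl]oxy}chromane-3,7,8-triol
Conditions: H2 (1 atm), Pd(OH)2/C, THF/MeOH 1:1, rt; stopped at the calculated uptake, filtration under argon
Reagents that add atoms: none
Why: Hydrogenolysis of six aryl benzyl ethers, which should cleave much faster than the crowded secondary C4–O–C4 ether or the ring C2–O1 bonds; neutral medium and low pressure protect the interflavanyl ether.

## Compound list

1 | 2,3,4-trihydroxybenzaldehyde | O=Cc1ccc(O)c(O)c1O | starting material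
2 | 3,4-bis(benzyloxy)-2-hydroxybenzaldehyde | O=Cc1ccc(OCc2ccccc2)c(OCc2ccccc2)c1O | intermediate
3 | 4-(benzyloxy)benzaldehyde | O=Cc1ccc(OCc2ccccc2)cc1 | starting material
4 | 1-(benzyloxy)-4-ethynylbenzene | C#Cc1ccc(OCc2ccccc2)cc1 | intermediate
5 | 2-[(E)-2-(4-benzyloxyphenyl)ethenyl]-1,3,2-benzodioxaborole (not isolated) | B1(/C=C/c2ccc(OCc3ccccc3)cc2)Oc2ccccc2O1 | intermediate
6 | [(E)-2-(4-benzyloxyphenyl)ethenyl]boronic acid | OB(O)/C=C/c1ccc(OCc2ccccc2)cc1 | intermediate
7 | rac-7,8-bis(benzyloxy)-2-[4-(benzyloxy)phenyl]-2H-chromene | C1(c2ccc(OCc3ccccc3)cc2)C=Cc2ccc(OCc3ccccc3)c(OCc3ccccc3)c2O1 | intermediate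
8 | rac-(2S,3R,4R)-7,8-bis(benzyloxy)-2-[4-(benzyloxy)phenyl]chromane-3,4-diol (2,3-trans-3,4-cis; racemate, the enantiomer carried on is drawn) | O[C@@H]1c2ccc(OCc3ccccc3)c(OCc3ccccc3)c2O[C@@H](c2ccc(OCc3ccccc3)cc2)[C@@H]1O | intermediate
9 | (2S,3R,4R)-7,8-bis(benzyloxy)-2-[4-(benzyloxy)phenyl]-4-hydroxychroman-3-yl (1S,4R)-4,7,7-trimethyl-3-oxo-2-oxabicyclo[2.2.1]heptane-1-carboxylate (camphanate) | O[C@@H]1c2ccc(OCc3ccccc3)c(OCc3ccccc3)c2O[C@@H](c2ccc(OCc3ccccc3)cc2)[C@@H]1OC(=O)[C@@]45CC[C@@](C)(C(=O)O4)C5(C)C | intermediate
10 | 2,3-bis(benzyloxy)-6-(dimethoxymethyl)phenol | COC(OC)c1ccc(OCc2ccccc2)c(OCc2ccccc2)c1O | intermediate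
11 | mixed methyl acetal of 2 with the C4 hydroxyl of 9 (both epimers at the acetal carbon) | COC(O[C@@H]1c2ccc(OCc3ccccc3)c(OCc3ccccc3)c2O[C@@H](c2ccc(OCc3ccccc3)cc2)[C@@H]1OC(=O)[C@@]45CC[C@@](C)(C(=O)O4)C5(C)C)c1ccc(OCc2ccccc2)c(OCc2ccccc2)c1O | intermediate
12 | pinacolborane (4,4,5,5-tetramethyl-1,3,2-dioxaborolane) | CC1(C)OBOC1(C)C | starting material
13 | 2-[(Z)-2-(4-benzyloxyphenyl)ethenyl]-4,4,5,5-tetramethyl-1,3,2-dioxaborolane | CC1(C)OB(/C=C\c2ccc(OCc3ccccc3)cc2)OC1(C)C | intermediate
14 | (E)-alkoxy ortho-quinone methide: 2,3-bis(benzyloxy)-6-[(unit B C4-oxy)methylidene]cyclohexa-2,4-dien-1-one (not isolated) | O=C1/C(=C/O[C@@H]6c2ccc(OCc3ccccc3)c(OCc3ccccc3)c2O[C@@H](c2ccc(OCc3ccccc3)cc2)[C@@H]6OC(=O)[C@@]45CC[C@@](C)(C(=O)O4)C5(C)C)C=CC(OCc2ccccc2)=C1OCc1ccccc1 | intermediate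
15 | all-cis C3-borylated dimer: unit A (2S,3R,4S)-7,8-bis(benzyloxy)-2-(4-benzyloxyphenyl)-3-(pinacolboryl)chroman-4-yl, ether-linked to O4 of the unit B camphanate | c1ccccc1COc1ccc([C@H]2Oc3c(ccc(OCc4ccccc4)c3OCc3ccccc3)[C@@H](O[C@@H]3c4ccc(OCc5ccccc5)c(OCc5ccccc5)c4O[C@@H](c4ccc(OCc5ccccc5)cc4)[C@@H]3OC(=O)[C@@]45CC[C@@](C)(C(=O)O4)C5(C)C)[C@H]2B2OC(C)(C)C(C)(C)O2)cc1 | intermediate
16 | dimer with free C3 hydroxyl on unit A (2R,3R,4R) and camphanate on O3 of unit B (2S,3R,4R) | c1ccccc1COc1ccc([C@H]2Oc3c(ccc(OCc4ccccc4)c3OCc3ccccc3)[C@@H](O[C@@H]3c4ccc(OCc5ccccc5)c(OCc5ccccc5)c4O[C@@H](c4ccc(OCc5ccccc5)cc4)[C@@H]3OC(=O)[C@@]45CC[C@@](C)(C(=O)O4)C5(C)C)[C@H]2O)cc1 | intermediate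
17 | 7,8,4'-tri-O-benzyl ether on both units of the target (both C3 hydroxyls free) | c1ccccc1COc1ccc([C@H]2Oc3c(ccc(OCc4ccccc4)c3OCc3ccccc3)[C@@H](O[C@@H]3c4ccc(OCc5ccccc5)c(OCc5ccccc5)c4O[C@@H](c4ccc(OCc5ccccc5)cc4)[C@@H]3O)[C@H]2O)cc1 | intermediate
18 | (2R,3R,4R)-2-(4-hydroxyphenyl)-4-{[(2S,3R,4R)-3,7,8-trihydroxy-2-(4-hydroxyphenyl)chroman-4-yl]oxy}chromane-3,7,8-triol | Oc1ccc([C@H]2Oc3c(ccc(O)c3O)[C@@H](O[C@@H]3c4ccc(O)c(O)c4O[C@@H](c4ccc(O)cc4)[C@@H]3O)[C@H]2O)cc1 | target

## Step count and risk

Total: 13 steps. Longest linear sequence: 10 steps (3 → 4 → 6 → 7 → 8 → 9 → 11 → 15 → 16 → 17 → 18).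

**Step 10 (key step, new method).** Several things can go wrong:
- loss of the unit B group from the ionised acetal, either by departure of a flavanyl cation or by exchange with the liberated methanol;
- deborylation (ipso substitution) in place of ring closure;
- bond rotation in a long-lived benzylic cation, eroding the 2,3-cis relationship;
- weak endo or facial selectivity;
- re-ionisation of the product at C4 followed by loss of boron.

The fallback uses known chemistry. It sets out from 9 and from the second ester of step 6, and returns at 16. Methanolysis (NaOMe, MeOH/THF) of (2R,3S,4S)-7,8-bis(benzyloxy)-2-[4-(benzyloxy)phenyl]-4-hydroxychroman-3-yl (1S,4R)-camphanate F1 gives (2R,3S,4S)-7,8-bis(benzyloxy)-2-[4-(benzyloxy)phenyl]chromane-3,4-diol F2. Acid-catalysed etherification (camphorsulfonic acid cat., 4 Å MS, CH2Cl2, −30 to 0 °C) with an excess of 9 follows. F2, armed by its free C3 hydroxyl, ionises at C4 while 9 is disarmed, and 9 adds anti to the C3 hydroxyl, as in the solvolytic 4-O-alkylation of flavan-3,4-diols. This should give the 2,4-cis-3,4-trans ether, the C3 epimer of 16 with unit A (2R,3S,4R) F3. Dess–Martin oxidation of its only free hydroxyl gives the unit A chroman-3-one (2R,4R) F4. LiBH(s-Bu)3 (THF, −78 °C) then delivers hydride anti to the C2 aryl and C4 alkoxy groups, the oxidation–reduction inversion used to turn 2,3-trans into 2,3-cis flavan-3-ols, and gives 16.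

**Step 8.** Incomplete exchange with a hindered secondary alcohol, or reversion and hydrolysis of the ortho-hydroxybenzyl acetal during isolation. The fallback sets out from 2 and 9 and returns at 11. Allylation of 2 (allyl bromide, K2CO3, DMF) gives 2-(allyloxy)-3,4-bis(benzyloxy)benzaldehyde F5. Acetalisation (HC(OMe)3, PPTS, MeOH) gives 2-(allyloxy)-3,4-bis(benzyloxy)-1-(dimethoxymethyl)benzene F6. Acetyl chloride (CH2Cl2, 0 °C) converts it into 2-(allyloxy)-3,4-bis(benzyloxy)-1-[chloro(methoxy)methyl]benzene F7, which alkylates 9 irreversibly (i-Pr2NEt, −40 to 0 °C) to the O-allyl ether of 11 F8. Pd(PPh3)4 (cat.) with morpholine in THF removes the allyl group and gives 11.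

**Step 6.** Competing acylation at O4 or at both hydroxyls, and failure of the two diastereomers to separate. The fallback sets out from 8 and returns at 9. Exhaustive acylation (camphanic chloride, DMAP, pyridine) gives the bis-esters, from which (2S,3S,4R)-7,8-bis(benzyloxy)-2-[4-(benzyloxy)phenyl]chromane-3,4-diyl bis[(1S,4R)-camphanate] F9 is separated. Methanolysis gives (2S,3R,4R)-7,8-bis(benzyloxy)-2-[4-(benzyloxy)phenyl]chromane-3,4-diol as the single enantiomer F10. Its stannylene acetal (Bu2SnO, PhMe, reflux with water removal) is acylated at the equatorial O3 by camphanic chloride at 0 °C to give 9.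

**Step 13.** Over-reduction: hydrogenolysis of the dibenzylic C4–O–C4 ether or of a C2–O1 bond once the phenols are free. The fallback sets out from 17 and returns at 18. Acetylation (Ac2O, pyridine, DMAP) gives the 3,3'-di-O-acetate of 17 F11, in which an acyloxy group next to each C4 retards cleavage of the benzylic C–O bonds electronically and sterically. Hydrogenolysis (H2, Pd(OH)2/C, EtOAc/MeOH) gives the 3,3'-di-O-acetate of 18 F12. Brief methanolysis (K2CO3 cat., degassed MeOH, 0 °C, argon, neutralised with an acidic resin) gives 18.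

**Step 9.** Leakage into the ordinary syn pathway, or isomerisation, giving the (E)-boronate that would lead to the 2,3-trans series. The fallback sets out from 4 and returns at 13. Deprotonation (n-BuLi, THF, −78 °C) and borylation with 2-isopropoxy-4,4,5,5-tetramethyl-1,3,2-dioxaborolane give 2-{[4-(benzyloxy)phenyl]ethynyl}-4,4,5,5-tetramethyl-1,3,2-dioxaborolane F13. Syn hydrozirconation (Cp2ZrHCl, THF, rt) followed by protonolysis with water, which retains configuration, gives 13.

## Further compounds

F1 | step 10 | (2R,3S,4S)-7,8-bis(benzyloxy)-2-[4-(benzyloxy)phenyl]-4-hydroxychroman-3-yl (1S,4R)-camphanate | O[C@H]1c2ccc(OCc3ccccc3)c(OCc3ccccc3)c2O[C@H](c2ccc(OCc3ccccc3)cc2)[C@H]1OC(=O)[C@@]45CC[C@@](C)(C(=O)O4)C5(C)C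
F2 | step 10 | (2R,3S,4S)-7,8-bis(benzyloxy)-2-[4-(benzyloxy)phenyl]chromane-3,4-diol | O[C@H]1c2ccc(OCc3ccccc3)c(OCc3ccccc3)c2O[C@H](c2ccc(OCc3ccccc3)cc2)[C@H]1O
F3 | step 10 | C3 epimer of 16 with unit A (2R,3S,4R) | c1ccccc1COc1ccc([C@H]2Oc3c(ccc(OCc4ccccc4)c3OCc3ccccc3)[C@@H](O[C@@H]3c4ccc(OCc5ccccc5)c(OCc5ccccc5)c4O[C@@H](c4ccc(OCc5ccccc5)cc4)[C@@H]3OC(=O)[C@@]45CC[C@@](C)(C(=O)O4)C5(C)C)[C@@H]2O)cc1
F4 | step 10 | unit A chroman-3-one (2R,4R) linked to the unit B camphanate | c1ccccc1COc1ccc([C@H]2Oc3c(ccc(OCc4ccccc4)c3OCc3ccccc3)[C@@H](O[C@@H]3c4ccc(OCc5ccccc5)c(OCc5ccccc5)c4O[C@@H](c4ccc(OCc5ccccc5)cc4)[C@@H]3OC(=O)[C@@]45CC[C@@](C)(C(=O)O4)C5(C)C)C2=O)cc1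
F5 | step 8 | 2-(allyloxy)-3,4-bis(benzyloxy)benzaldehyde | C=CCOc1c(C=O)ccc(OCc2ccccc2)c1OCc1ccccc1
F6 | step 8 | 2-(allyloxy)-3,4-bis(benzyloxy)-1-(dimethoxymethyl)benzene | C=CCOc1c(C(OC)OC)ccc(OCc2ccccc2)c1OCc1ccccc1
F7 | step 8 | 2-(allyloxy)-3,4-bis(benzyloxy)-1-[chloro(methoxy)methyl]benzene | C=CCOc1c(C(Cl)OC)ccc(OCc2ccccc2)c1OCc1ccccc1
F8 | step 8 | O-allyl ether of 11 | C=CCOc1c(C(OC)O[C@@H]6c2ccc(OCc3ccccc3)c(OCc3ccccc3)c2O[C@@H](c2ccc(OCc3ccccc3)cc2)[C@@H]6OC(=O)[C@@]45CC[C@@](C)(C(=O)O4)C5(C)C)ccc(OCc2ccccc2)c1OCc1ccccc1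
F9 | step 6 | (2S,3S,4R)-7,8-bis(benzyloxy)-2-[4-(benzyloxy)phenyl]chromane-3,4-diyl bis[(1S,4R)-camphanate] | O=C(O[C@@H]1c2ccc(OCc3ccccc3)c(OCc3ccccc3)c2O[C@@H](c2ccc(OCc3ccccc3)cc2)[C@@H]1OC(=O)[C@@]45CC[C@@](C)(C(=O)O4)C5(C)C)[C@@]67CC[C@@](C)(C(=O)O6)C7(C)C
F10 | step 6 | (2S,3R,4R)-7,8-bis(benzyloxy)-2-[4-(benzyloxy)phenyl]chromane-3,4-diol, single enantiomer (same drawing as racemic 8) | O[C@@H]1c2ccc(OCc3ccccc3)c(OCc3ccccc3)c2O[C@@H](c2ccc(OCc3ccccc3)cc2)[C@@H]1O
F11 | step 13 | 3,3'-di-O-acetate of 17 | c1ccccc1COc1ccc([C@H]2Oc3c(ccc(OCc4ccccc4)c3OCc3ccccc3)[C@@H](O[C@@H]3c4ccc(OCc5ccccc5)c(OCc5ccccc5)c4O[C@@H](c4ccc(OCc5ccccc5)cc4)[C@@H]3OC(C)=O)[C@H]2OC(C)=O)cc1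
F12 | step 13 | 3,3'-di-O-acetate of 18 | Oc1ccc([C@H]2Oc3c(ccc(O)c3O)[C@@H](O[C@@H]3c4ccc(O)c(O)c4O[C@@H](c4ccc(O)cc4)[C@@H]3OC(C)=O)[C@H]2OC(C)=O)cc1
F13 | step 9 | 2-{[4-(benzyloxy)phenyl]ethynyl}-4,4,5,5-tetramethyl-1,3,2-dioxaborolane | CC1(C)OB(C#Cc2ccc(OCc3ccccc3)cc2)OC1(C)C
A1 | alternative 1 | octa-O-benzyl ether of 18 | c1ccccc1COc1ccc([C@H]2Oc3c(ccc(OCc4ccccc4)c3OCc3ccccc3)[C@@H](O[C@@H]3c4ccc(OCc5ccccc5)c(OCc5ccccc5)c4O[C@@H](c4ccc(OCc5ccccc5)cc4)[C@@H]3OCc3ccccc3)[C@H]2OCc2ccccc2)cc1
A2 | alternative 1 | open-chain bis(2-bromoaryl) diol, the two 1,3-diaryl-2-benzyloxypropane chains joined by the C4–O–C4 ether, free C2 hydroxyls | Brc1c(OCc2ccccc2)c(OCc2ccccc2)ccc1[C@@H](O[C@H](c1ccc(OCc2ccccc2)c(OCc2ccccc2)c1Br)[C@@H](OCc1ccccc1)[C@@H](O)c1ccc(OCc2ccccc2)cc1)[C@@H](OCc1ccccc1)[C@H](O)c1ccc(OCc2ccccc2)cc1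
A3 | alternative 2 | protected target with 4'-O-triisopropylsilyl on unit A and free 4'-hydroxyl on unit B (2S) | CC(C)[Si](C(C)C)(C(C)C)Oc1ccc([C@H]2Oc3c(ccc(OCc4ccccc4)c3OCc3ccccc3)[C@@H](O[C@@H]3c4ccc(OCc5ccccc5)c(OCc5ccccc5)c4O[C@@H](c4ccc(O)cc4)[C@@H]3OCc3ccccc3)[C@H]2OCc2ccccc2)cc1
A4 | alternative 2 | C2 epimer of A3 with both units all-cis | CC(C)[Si](C(C)C)(C(C)C)Oc1ccc([C@H]2Oc3c(ccc(OCc4ccccc4)c3OCc3ccccc3)[C@@H](O[C@@H]3c4ccc(OCc5ccccc5)c(OCc5ccccc5)c4O[C@H](c4ccc(O)cc4)[C@@H]3OCc3ccccc3)[C@H]2OCc2ccccc2)cc1
A5 | alternative 3 | 2,3-bis(benzyloxy)phenol carrying the open unit B chain ortho to the hydroxyl, with unit A attached through the ether | Oc1c(OCc2ccccc2)c(OCc2ccccc2)ccc1[C@@H](O[C@@H]1c2ccc(OCc3ccccc3)c(OCc3ccccc3)c2O[C@H](c2ccc(OCc3ccccc3)cc2)[C@@H]1OCc1ccccc1)[C@@H](OCc1ccccc1)[C@H](O[Si](CC)(CC)CC)c1ccc(OCc2ccccc2)cc1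
A6 | alternative 3 | 2,3-bis(benzyloxy)-4-chlorocyclobut-2-en-1-one | O=C1C(OCc2ccccc2)=C(OCc2ccccc2)C1Cl
A7 | alternative 3 | (E)-alkenyl(tributyl)stannane carrying the unit B chain and unit A | CCCC[Sn](CCCC)(CCCC)/C=C/[C@@H](O[C@@H]1c2ccc(OCc3ccccc3)c(OCc3ccccc3)c2O[C@H](c2ccc(OCc3ccccc3)cc2)[C@@H]1OCc1ccccc1)[C@@H](OCc1ccccc1)[C@H](O[Si](CC)(CC)CC)c1ccc(OCc2ccccc2)cc1
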